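The cis-decalin is disconnected at C9–C10 (eremophilane numbering), the bond between the ring fusion carbon and the acyloxy carbinol of ring B. A C9 radical flanked by the C8 ketone and one chlorine, released from a dichloromethyl ketone, cyclises 6-exo onto the C10=C1 alkene of a ring A cyclohexene. Because its chain hangs from the quaternary C5, it reaches C10 only anti to the pseudoaxial C5 methyl: one step closes ring B, sets the cis fusion and leaves a C9 chloride that is exchanged for senecioate. The precursor is a monocyclic cyclohexene; its C3, C4 and C5 centres come from one silyloxy centre, and an ene-type acylation of a prenyl group supplies the isopropenyl ketone chain.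

Key step: step 9

Numbering: eremophilane numbering is used for all compounds (ring A = C1–C5 and C10; ring B = C5–C10; C11–C13 isopropenyl on C7; C14 on C5; C15 on C4).
Assumption 1: the (S,S) lithium amide is taken to give the (R) enol ether 3, by analogy with other 4-substituted cyclohexanones; if the sense is opposite, the (R,R) amide is used.
Assumption 2: C7 and C9 are both α to the C8 ketone and both substituents are equatorial in the target, so the 7β,9β arrangement is taken as the thermodynamic one among the isopropenyl isomers.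

Step 1
Reactants: 1 4-(tert-butyldimethylsilyloxy)cyclohexan-1-one
Product: 3 (R)-tert-butyldimethyl{[4-(trimethylsilyloxy)cyclohex-3-en-1-yl]oxy}silane, via lithium enolate 2 (not isolated)
Conditions: (S,S)-bis(1-phenylethyl)amine, n-BuLi, LiCl, Me3SiCl (in situ quench), THF, −78 °C
Reagents that add atoms: chlorotrimethylsilane, C[Si](C)(C)Cl
Why: Enantiotopic α-deprotonation of the prochiral ketone by the C2-symmetric chiral lithium amide with in situ O-silylation (chiral base desymmetrisation) should fix C3 as R, the centre from which all others are derived.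

Step 2
Reactants: 3 (R)-tert-butyldimethyl{[4-(trimethylsilyloxy)cyclohex-3-en-1-yl]oxy}silane
Product: 4 (R)-4-(tert-butyldimethylsilyloxy)cyclohex-2-en-1-one
Conditions: Pd(OAc)2 (1.05 equiv), MeCN, rt
Reagents that add atoms: none
Why: Saegusa–Ito oxidation (palladation of the silyl enol ether, then β-hydride elimination) should give the enone regiospecifically and leave C3 untouched.

Step 3
Reactants: 4 (R)-4-(tert-butyldimethylsilyloxy)cyclohex-2-en-1-one
Product: 5 (R)-4-(tert-butyldimethylsilyloxy)-2-iodocyclohex-2-en-1-one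
Conditions: I2, pyridine, CH2Cl2, 0 °C to rt
Reagents that add atoms: iodine, II
Why: Pyridine-mediated addition–iodination–elimination (Baylis–Hillman-type α-iodination of an enone) should place the handle for the C14 methyl on the α-carbon, the future C5.

Step 4
Reactants: 5 (R)-4-(tert-butyldimethylsilyloxy)-2-iodocyclohex-2-en-1-one
Product: 6 (R)-4-(tert-butyldimethylsilyloxy)-2-methylcyclohex-2-en-1-one
Conditions: Me4Sn, Pd2(dba)3 (cat.), AsPh3, CuI, NMP, 60 °C
Reagents that add atoms: tetramethylstannane, C[Sn](C)(C)C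
Why: Stille coupling of the α-iodoenone should install the C14 methyl without disturbing the γ-silyloxy enone.

Step 5
Reactants: 6 (R)-4-(tert-butyldimethylsilyloxy)-2-methylcyclohex-2-en-1-one; 7 1-bromo-3-methylbut-2-ene
Product: 9 (2R,3R,4R)-4-(tert-butyldimethylsilyloxy)-2,3-dimethyl-2-(3-methylbut-2-en-1-yl)cyclohexan-1-one, via lithium enolate 8 (not isolated)
Conditions: Me2CuLi (from MeLi and CuI), Et2O, −78 to −40 °C; then 7, HMPA, THF, −40 to 0 °C
Reagents that add atoms: lithium dimethylcuprate, [Li+].C[Cu-]C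
Why: Tandem cuprate conjugate addition–enolate alkylation: the methyl should add anti to the C3 silyloxy group (sets C4), and the regiodefined enolate 8 should be prenylated anti to the new C4 methyl, held pseudoaxial by allylic 1,2-strain, which sets the quaternary C5 with C14 cis to C15.

Step 6
Reactants: 9 (2R,3R,4R)-4-(tert-butyldimethylsilyloxy)-2,3-dimethyl-2-(3-methylbut-2-en-1-yl)cyclohexan-1-one
Product: 11 (4R,5R,6R)-4-(tert-butyldimethylsilyloxy)-5,6-dimethyl-6-(3-methylbut-2-en-1-yl)cyclohex-1-en-1-yl trifluoromethanesulfonate, via potassium enolate 10 (not isolated)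
Conditions: KN(SiMe3)2, THF, −78 °C; then PhNTf2, −78 to 0 °C
Reagents that add atoms: N-phenylbis(trifluoromethanesulfonimide), O=S(=O)(N(c1ccccc1)S(=O)(=O)C(F)(F)F)C(F)(F)F
Why: The ketone can enolise only toward C1 because C5 is quaternary, so O-sulfonylation of the enolate should give a single enol triflate.

Step 7
Reactants: 11 (4R,5R,6R)-4-(tert-butyldimethylsilyloxy)-5,6-dimethyl-6-(3-methylbut-2-en-1-yl)cyclohex-1-en-1-yl trifluoromethanesulfonate
Product: 12 tert-butyl{[(1R,5S,6R)-5,6-dimethyl-5-(3-methylbut-2-en-1-yl)cyclohex-3-en-1-yl]oxy}dimethylsilane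
Conditions: Pd(OAc)2 (cat.), PPh3, HCO2H, n-Bu3N, DMF, 60 °C
Reagents that add atoms: none
Why: Palladium-catalysed formate reduction of the enol triflate (oxidative addition, formate exchange, decarboxylation, reductive elimination) should replace the triflate by hydrogen and leave the C10=C1 alkene beside the quaternary C5.

Step 8
Reactants: 12 tert-butyl{[(1R,5S,6R)-5,6-dimethyl-5-(3-methylbut-2-en-1-yl)cyclohex-3-en-1-yl]oxy}dimethylsilane; 13 dichloroacetyl chloride
Product: 14 1,1-dichloro-3-{[(1S,5R,6R)-5-(tert-butyldimethylsilyloxy)-1,6-dimethylcyclohex-2-en-1-yl]methyl}-4-methylpent-4-en-2-one as a mixture of C7 epimers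
Conditions: EtAlCl2, CH2Cl2, −78 °C
Reagents that add atoms: none
Why: Ene-type (aliphatic Friedel–Crafts) acylation: the acylium should attack the less substituted carbon of the trisubstituted prenyl alkene, far more nucleophilic than the hindered ring alkene, and loss of a methyl proton should give the β,γ-unsaturated isopropenyl ketone; C7 is not controlled here and is corrected in step 10.

Step 9
Reactants: 14 1,1-dichloro-3-{[(1S,5R,6R)-5-(tert-butyldimethylsilyloxy)-1,6-dimethylcyclohex-2-en-1-yl]methyl}-4-methylpent-4-en-2-one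
Product: 15 (3R,4R,5R,10S)-3-(tert-butyldimethylsilyloxy)-9-chloroeremophil-11-en-8-one as a mixture of C7 and C9 epimers
Conditions: n-Bu3SnH (1.05 equiv, syringe pump), AIBN (cat.), benzene, 80 °C, high dilution
Reagents that add atoms: none
Why: The stannyl radical abstracts one chlorine to give an α-chloro-α-keto radical at C9, which adds to C10 of the ring A alkene, and the resulting secondary C1 radical takes hydrogen from the stannane. The closest known reaction type is the tin hydride-mediated reductive cyclisation of α-halo ketone radicals onto cycloalkenes. Ring B is closed in the 6-exo-trig mode. C10 is set by a chair-like transition state in which the chain is pseudoequatorial on C5 and attacks the alkene face anti to the pseudoaxial C14 methyl, so H10 ends cis to C14 (cis fusion); C9 forms as chloride epimers that converge in step 10. The step needs 6-exo closure to beat 7-endo attack at C1, direct reduction and loss of the second chlorine: C10 is the nearer alkene carbon, the isopropenyl group is reachable only by 4-exo or 5-endo modes, the stannane is kept dilute, and the dichloromethyl group should react faster than the monochloride product.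

Step 10
Reactants: 15 (3R,4R,5R,10S)-3-(tert-butyldimethylsilyloxy)-9-chloroeremophil-11-en-8-one; 16 3-methylbut-2-enoic acid
Product: 17 (3R,4R,5R,7R,9R,10S)-3-(tert-butyldimethylsilyloxy)-9-(3-methylbut-2-enoyloxy)eremophil-11-en-8-one
Conditions: 16, Cs2CO3, n-Bu4NI (cat.), DMF, 40 °C; then DBU (0.2 equiv), 0 °C, short contact, AcOH quench
Reagents that add atoms: none
Why: SN2 displacement of the α-keto chloride by the carboxylate (fastest for the axial C–Cl aligned with the carbonyl π system) should give the α-acyloxy ketone, and brief base treatment should equilibrate C7 and C9 to the all-equatorial 7β,9β isomer through kinetic α-protonation of the enolates.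

Step 11
Reactants: 17 (3R,4R,5R,7R,9R,10S)-3-(tert-butyldimethylsilyloxy)-9-(3-methylbut-2-enoyloxy)eremophil-11-en-8-one
Product: 18 (3R,4R,5R,7R,9R,10S)-3-hydroxy-9-(3-methylbut-2-enoyloxy)eremophil-11-en-8-one
Conditions: HF·pyridine, pyridine, THF, 0 °C to rt
Reagents that add atoms: none
Why: Fluoride cleavage of the secondary silyl ether under buffered, weakly acidic conditions should free the C3 hydroxyl without enolising the C8 ketone or touching the senecioate.

Step 12
Reactants: 18 (3R,4R,5R,7R,9R,10S)-3-hydroxy-9-(3-methylbut-2-enoyloxy)eremophil-11-en-8-one; 19 (Z)-2-methylbut-2-enoic acid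
Product: 20 (3R,4R,5R,7R,9R,10S)-3-[(Z)-2-methylbut-2-enoyloxy]-9-(3-methylbut-2-enoyloxy)eremophil-11-en-8-one
Conditions: 19, 2,4,6-trichlorobenzoyl chloride, Et3N, toluene, rt, filter; then 18, toluene, 80 °C
Reagents that add atoms: none
Why: Yamaguchi-type esterification through the preformed mixed anhydride, heated with the alcohol without a nucleophilic catalyst, should acylate the equatorial C3 hydroxyl while keeping the Z geometry of the angelate.

Compound list
1 | 4-(tert-butyldimethylsilyloxy)cyclohexan-1-one | CC(C)(C)[Si](C)(C)OC1CCC(=O)CC1 | starting material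
2 | lithium (R)-4-(tert-butyldimethylsilyloxy)cyclohex-1-en-1-olate | [Li+].[O-]C1=CC[C@H](O[Si](C)(C)C(C)(C)C)CC1 | intermediate (not isolated)
3 | (R)-tert-butyldimethyl{[4-(trimethylsilyloxy)cyclohex-3-en-1-yl]oxy}silane | C[Si](C)(C)OC1=CC[C@H](O[Si](C)(C)C(C)(C)C)CC1 | intermediate
4 | (R)-4-(tert-butyldimethylsilyloxy)cyclohex-2-en-1-one | O=C1C=C[C@H](O[Si](C)(C)C(C)(C)C)CC1 | intermediate
5 | (R)-4-(tert-butyldimethylsilyloxy)-2-iodocyclohex-2-en-1-one | O=C1C(I)=C[C@H](O[Si](C)(C)C(C)(C)C)CC1 | intermediate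
6 | (R)-4-(tert-butyldimethylsilyloxy)-2-methylcyclohex-2-en-1-one | CC1=C[C@H](O[Si](C)(C)C(C)(C)C)CCC1=O | intermediate
7 | 1-bromo-3-methylbut-2-ene (prenyl bromide) | CC(C)=CCBr | starting material
8 | lithium (3R,4R)-4-(tert-butyldimethylsilyloxy)-2,3-dimethylcyclohex-1-en-1-olate | CC1=C([O-])CC[C@@H](O[Si](C)(C)C(C)(C)C)[C@@H]1C.[Li+] | intermediate (not isolated)
9 | (2R,3R,4R)-4-(tert-butyldimethylsilyloxy)-2,3-dimethyl-2-(3-methylbut-2-en-1-yl)cyclohexan-1-one | CC(C)=CC[C@@]1(C)C(=O)CC[C@@H](O[Si](C)(C)C(C)(C)C)[C@@H]1C | intermediate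
10 | potassium (4R,5R,6R)-4-(tert-butyldimethylsilyloxy)-5,6-dimethyl-6-(3-methylbut-2-en-1-yl)cyclohex-1-en-1-olate | CC(C)=CC[C@@]1(C)C([O-])=CC[C@@H](O[Si](C)(C)C(C)(C)C)[C@@H]1C.[K+] | intermediate (not isolated)
11 | (4R,5R,6R)-4-(tert-butyldimethylsilyloxy)-5,6-dimethyl-6-(3-methylbut-2-en-1-yl)cyclohex-1-en-1-yl trifluoromethanesulfonate | CC(C)=CC[C@@]1(C)C(OS(=O)(=O)C(F)(F)F)=CC[C@@H](O[Si](C)(C)C(C)(C)C)[C@@H]1C | intermediate
12 | tert-butyl{[(1R,5S,6R)-5,6-dimethyl-5-(3-methylbut-2-en-1-yl)cyclohex-3-en-1-yl]oxy}dimethylsilane | CC(C)=CC[C@@]1(C)C=CC[C@@H](O[Si](C)(C)C(C)(C)C)[C@@H]1C | intermediate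
13 | dichloroacetyl chloride | O=C(Cl)C(Cl)Cl | starting material
14 | 1,1-dichloro-3-{[(1S,5R,6R)-5-(tert-butyldimethylsilyloxy)-1,6-dimethylcyclohex-2-en-1-yl]methyl}-4-methylpent-4-en-2-one (C7 epimers) | C=C(C)C(C[C@@]1(C)C=CC[C@@H](O[Si](C)(C)C(C)(C)C)[C@@H]1C)C(=O)C(Cl)Cl | intermediate
15 | (3R,4R,5R,10S)-3-(tert-butyldimethylsilyloxy)-9-chloroeremophil-11-en-8-one (3α-silyloxy, 10βH; C7 and C9 epimers) | C=C(C)C1C[C@@]2(C)[C@H](CC[C@@H](O[Si](C)(C)C(C)(C)C)[C@@H]2C)C(Cl)C1=O | intermediate
16 | 3-methylbut-2-enoic acid (senecioic acid) | CC(C)=CC(=O)O | starting material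
17 | (3R,4R,5R,7R,9R,10S)-3-(tert-butyldimethylsilyloxy)-9-(3-methylbut-2-enoyloxy)eremophil-11-en-8-one | C=C(C)[C@H]1C[C@@]2(C)[C@H](CC[C@@H](O[Si](C)(C)C(C)(C)C)[C@@H]2C)[C@@H](OC(=O)C=C(C)C)C1=O | intermediate
18 | (3R,4R,5R,7R,9R,10S)-3-hydroxy-9-(3-methylbut-2-enoyloxy)eremophil-11-en-8-one | C=C(C)[C@H]1C[C@@]2(C)[C@H](CC[C@@H](O)[C@@H]2C)[C@@H](OC(=O)C=C(C)C)C1=O | intermediate
19 | (Z)-2-methylbut-2-enoic acid (angelic acid) | C/C=C(/C)C(=O)O | starting material
20 | (3R,4R,5R,7R,9R,10S)-3-[(Z)-2-methylbut-2-enoyloxy]-9-(3-methylbut-2-enoyloxy)eremophil-11-en-8-one (3α-angeloyloxy-9β-senecioyloxy-10βH-eremophil-11-en-8-one) | C=C(C)[C@H]1C[C@@]2(C)[C@H](CC[C@@H](OC(=O)/C(C)=C\C)[C@@H]2C)[C@@H](OC(=O)C=C(C)C)C1=O | target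

Total step count: 12. Longest linear sequence: 12 steps (from 1).

Steps most likely to fail

Step 9. The C9 radical may take hydrogen before it cyclises, abstract an allylic hydrogen from the isopropenyl methyl (1,5-transfer), or close 7-endo at C1. The fallback closes ring B by an anionic instead of a radical event; it sets out from ketone 9 and comes back at chloro ketone 15. EtAlCl2-promoted acylation of the prenyl group of 9 with acetyl chloride should give 3-{[(1R,2R,3R)-3-(tert-butyldimethylsilyloxy)-1,2-dimethyl-6-oxocyclohexyl]methyl}-4-methylpent-4-en-2-one F1. Intramolecular aldol condensation of its C9 methyl onto the C10 ketone (pyrrolidine, AcOH, toluene, 80 °C) should give 3α-(tert-butyldimethylsilyloxy)eremophila-9,11-dien-8-one F2. Conjugate reduction with catalytic [(Ph3P)CuH]6 and PhMe2SiH should deliver hydride axially to C10 on the C14 face and give the cis-fused 3α-(tert-butyldimethylsilyloxy)-8-(dimethylphenylsilyloxy)-10βH-eremophila-8,11-diene F3. N-Chlorosuccinimide (THF, 0 °C) should then chlorinate C9 and return 15.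

Step 8. The acylium–Lewis acid mixture may strip the silyl ether, attack the ring alkene, or move the new double bond into conjugation. The fallback replaces the acylation by a formaldehyde ene reaction and a one-carbon homologation; it sets out from alkene 12 and comes back at ketone 14. Paraformaldehyde with Me2AlCl (CH2Cl2, 0 °C) should give the ene adduct 2-{[(1S,5R,6R)-5-(tert-butyldimethylsilyloxy)-1,6-dimethylcyclohex-2-en-1-yl]methyl}-3-methylbut-3-en-1-ol F4. Dess–Martin oxidation should give 2-{[(1S,5R,6R)-5-(tert-butyldimethylsilyloxy)-1,6-dimethylcyclohex-2-en-1-yl]methyl}-3-methylbut-3-enal F5. Addition of LiCHCl2 (from CH2Cl2 and LDA, THF, −100 °C) should give 1,1-dichloro-3-{[(1S,5R,6R)-5-(tert-butyldimethylsilyloxy)-1,6-dimethylcyclohex-2-en-1-yl]methyl}-4-methylpent-4-en-2-ol F6. A second Dess–Martin oxidation should give 14.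

Step 10. The carboxylate may cause elimination to the 9(10)-enone or a Favorskii-type ring contraction instead of substitution, and the base treatment may move the isopropenyl double bond into conjugation or shift the acyl group. The fallback brings in the C9 oxygen by enolate oxidation; it sets out from chloro ketone 15 and comes back at 17. Zinc and Me3SiCl (THF, rt) should reduce the C–Cl bond and trap the regiodefined enolate as 3α-(tert-butyldimethylsilyloxy)-8-(trimethylsilyloxy)-10βH-eremophila-8,11-diene F7. Rubottom oxidation with dimethyldioxirane (acetone, −78 °C, then citric acid in MeOH) should attack the open β face and give 3α-(tert-butyldimethylsilyloxy)-9-hydroxy-10βH-eremophil-11-en-8-one F8. Acylation with 3-methylbut-2-enoyl chloride and pyridine (CH2Cl2, 0 °C) should give 17.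

Further compounds
F1 | step 9 | 3-{[(1R,2R,3R)-3-(tert-butyldimethylsilyloxy)-1,2-dimethyl-6-oxocyclohexyl]methyl}-4-methylpent-4-en-2-one | C=C(C)C(C[C@@]1(C)C(=O)CC[C@@H](O[Si](C)(C)C(C)(C)C)[C@@H]1C)C(C)=O
F2 | step 9 | 3α-(tert-butyldimethylsilyloxy)eremophila-9,11-dien-8-one | C=C(C)C1C[C@@]2(C)C(=CC1=O)CC[C@@H](O[Si](C)(C)C(C)(C)C)[C@@H]2C
F3 | step 9 | 3α-(tert-butyldimethylsilyloxy)-8-(dimethylphenylsilyloxy)-10βH-eremophila-8,11-diene | C=C(C)C1C[C@@]2(C)[C@H](CC[C@@H](O[Si](C)(C)C(C)(C)C)[C@@H]2C)C=C1O[Si](C)(C)c1ccccc1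
F4 | step 8 | 2-{[(1S,5R,6R)-5-(tert-butyldimethylsilyloxy)-1,6-dimethylcyclohex-2-en-1-yl]methyl}-3-methylbut-3-en-1-ol | C=C(C)C(CO)C[C@@]1(C)C=CC[C@@H](O[Si](C)(C)C(C)(C)C)[C@@H]1C
F5 | step 8 | 2-{[(1S,5R,6R)-5-(tert-butyldimethylsilyloxy)-1,6-dimethylcyclohex-2-en-1-yl]methyl}-3-methylbut-3-enal | C=C(C)C(C=O)C[C@@]1(C)C=CC[C@@H](O[Si](C)(C)C(C)(C)C)[C@@H]1C
F6 | step 8 | 1,1-dichloro-3-{[(1S,5R,6R)-5-(tert-butyldimethylsilyloxy)-1,6-dimethylcyclohex-2-en-1-yl]methyl}-4-methylpent-4-en-2-ol | C=C(C)C(C(O)C(Cl)Cl)C[C@@]1(C)C=CC[C@@H](O[Si](C)(C)C(C)(C)C)[C@@H]1C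
F7 | step 10 | 3α-(tert-butyldimethylsilyloxy)-8-(trimethylsilyloxy)-10βH-eremophila-8,11-diene | C=C(C)C1C[C@@]2(C)[C@H](CC[C@@H](O[Si](C)(C)C(C)(C)C)[C@@H]2C)C=C1O[Si](C)(C)C
F8 | step 10 | 3α-(tert-butyldimethylsilyloxy)-9-hydroxy-10βH-eremophil-11-en-8-one | C=C(C)C1C[C@@]2(C)[C@H](CC[C@@H](O[Si](C)(C)C(C)(C)C)[C@@H]2C)C(O)C1=O
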